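In the teal run, 59.0% of the partner charged stands as target at 30.0 h, while 48.7% of the substrate has not become target. So partner, the limiting reagent in teal, seems to go somewhere else too. Let us keep a ledger of it.

| flask | substrate | partner | capture agent | free catalyst | remark |
|---|---|---|---|---|---|
| teal | 0.42 M | 0.87 equiv | 0.021 M | 2 mol% | run made earlier |
| grey | 0.42 M | 2 equiv | 0.021 M | 2 mol% | run made earlier |
| violet | 0.42 M | 1.3 equiv | 0.021 M | 3 mol% | run made earlier |
| flask | 0.42 M | 1.30 equiv | 0.0210 M | 2 mol% |  |

| teal: time / h | teal: target / % | grey: time / h | grey: target / % | violet: time / h | violet: target / % |
|---|---|---|---|---|---|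
| 2.50 | 15.1 | 2.50 | 27.5 | 4.00 | 40.9 |
| 6.00 | 27.9 | 6.00 | 48.2 | 10.0 | 63.5 |
| 12.0 | 41.4 | 12.0 | 64.8 | 20.0 | 74.6 |
| 30.0 | 51.3 | 30.0 | 79.9 | 30.0 | 77.4 |

(scatter of a reading: 0.5 percentage points)



- apparent order in free catalyst when 50% of the substrate are converted (percent change of the rate of making target for one percent more free catalyst charged)
- factor on the rate of making target when 50% of the substrate are converted if partner is charged twice over

My reckoning makes two suppositions. Each target costs one partner, at a rate proportional to catalyst times partner. The missing partner pairs with itself, at a rate proportional to partner squared. Dividing the two rates and integrating gives: target made = m ln[(m + partner charged)/(m + partner left)]. Here m is proportional to catalyst.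

Count the target at 30.0 h as the whole yield of the charge, and solve by one round of trial. Teal then reads 0.217 M for m, the crossover level: the partner concentration at which the catalyst route and the pairing consume partner equally. Violet, read the same way, gives 0.330 M. Scaled back to 2 mol% catalyst, that is 0.220 M, close to teal.

The flask has teal's catalyst loading, so I use teal's reading of m. My reckoned books for the flask at 50% conversion, with no partner counted as held on the catalyst, run as follows. Of 0.546 M partner charged, 0.210 M has become target, 0.0731 M is left, and 0.263 M has paired. On my suppositions the rate is catalyst times partner left, and differentiating the ledger with respect to m gives an order in catalyst of 3.00. Of that, 2.00 comes through the partner left.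

The forecast gives 1.6 for the order and 2.8 for doubling partner. In its words: “More catalyst therefore acts directly and also spares decay”. My order is higher.

The simulation gives an order of 2.6 and a factor of 2.85.

    partner + free catalyst → catalyst intermediate A (k = 12.0 /M/h)
    substrate + catalyst intermediate A ⇌ catalyst intermediate B (K = 3.60 /M, k = 140 /M/h)
    catalyst intermediate B ⇌ by-product + catalyst intermediate C (K = 0.440 M, k = 400 /h)
    catalyst intermediate C → free catalyst + target (k = 150 /h)
    2 partner → self-condensation product (k = 0.190 /M/h)
    catalyst intermediate B + capture agent → trapped intermediate (k = 14.0 /M/h)

At the start of the flask, the step from partner and free catalyst to catalyst intermediate A used partner at 0.49 of the rate of self-condensation. With partner left at zero, the crossover level gives the flask a final target of 65.0%, and the flask holds 67.0% at 250 h. For the grey run it gives a final target of 81.9%, and the reading at 30.0 h is 79.9%.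

The numbers in the tables are simulated from invented constants; noise was put on by code.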